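**One molecule.** Follow one molecule of X and ask what chance it has, each minute, of becoming G. If that chance does not depend on what stands around the molecule, the share turned at a given time does not depend on the charge.

| setting | delta | theta | alpha | eta | epsilon |
|---|---|---|---|---|---|
| X | 0.400 M | 0.200 M | 0.400 M | 0.600 M | 0.200 M |
| L | 0.00200 M | 0.00200 M | 0.00400 M | 0.00200 M | 0.00400 M |
| time |  |  |  |  | 22 min |

| run | time / min | [G] / M |
|---|---|---|
| delta run | 3.7 | 0.099 |
| delta run | 7.3 | 0.181 |
| delta run | 11 | 0.233 |
| delta run | 15 | 0.281 |
| delta run | 18 | 0.307 |
| delta run | 22 | 0.333 |
| theta run | 3.7 | 0.055 |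
| theta run | 7.3 | 0.078 |
| theta run | 11 | 0.109 |
| theta run | 15 | 0.145 |
| theta run | 18 | 0.157 |
| theta run | 22 | 0.172 |
| alpha run | 3.7 | 0.099 |
| alpha run | 7.3 | 0.188 |
| alpha run | 11 | 0.233 |
| alpha run | 15 | 0.278 |
| alpha run | 18 | 0.310 |
| alpha run | 22 | 0.334 |
| eta run | 3.7 | 0.156 |
| eta run | 7.3 | 0.269 |
| eta run | 11 | 0.354 |
| eta run | 15 | 0.420 |
| eta run | 18 | 0.448 |
| eta run | 22 | 0.494 |

(each reading ± 0.006 M)

- Overall: X -> G, with L as catalyst.
- Constant volume, constant temperature.
- The analysis sees a species whether free or bound.
- An order is taken over about fifteen percent of the charge, up and down.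

- how the opening rate goes with [L] round the charge of the delta run: the exponent of the rate at two percent of X gone to G
- how the opening rate goes with [X] round the charge of the delta run: the exponent of the rate at two percent of X gone to G (one fixed amount of G, the same in the runs compared)
- the theta run starts with 0.200 M less of X than the delta run, and with no G. Compared where both hold the same amount of X, once fifteen percent of what the theta run was charged with has turned into G, is the theta run faster, slower or alike (within a tenth)?
- G in the epsilon run at 22 min, as a share of the X charged

**Two neighbours.** The epsilon flask's close neighbour is the theta run, with the same X and half its L, so I first asked what a change of L does. The delta and alpha runs answer that, since the alpha run holds twice the L. At the last reading they held 0.333 M and 0.334 M of G, a gap smaller than the scatter of 0.006 M.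

The alpha run has epsilon's L, so I took from it κ, the chance per minute that one X becomes G, reckoned as ln(X charged / X left) over the time: 0.0819 min⁻¹. The delta run gives 0.0812 min⁻¹, about the same, so the two runs end together.

Charge did not seem to shift it either. At the last reading the theta run had turned 86.0% of its X and the delta run 83.2%. But one scatter on theta's charge is worth 3.00%, so I read these as one share.

**My reckoning.** A steady κ means pseudo-first-order decay: first order in X, no visible order in L, and the theta and delta runs alike at equal X. For the epsilon run I reckoned 1 − exp(−κt), which gives 83.5%.

**The forecast.** The forecast gave 0 for L, 1 for X, alike and 84%, a little above my share, on the ground that "The alpha run, with twice the L, tracks the delta run within noise at every reading".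

**The result.** The flask gave 0.027 for L, 1.0 for X, alike for the comparison and 83.1% for the epsilon run.

    L + X ⇌ LX (78.60 M⁻¹ min⁻¹, 101.4 min⁻¹)
    LX → G + L (42.54 min⁻¹)
    X → G (0.07500 min⁻¹)
    2 L ⇌ L2, settled at all times (29900 M⁻¹)

**The fork.** The epsilon share gives κ = 0.0808 min⁻¹. Of that chance, nearly all belongs to the direct step X → G, at 0.0750 min⁻¹. The remaining 0.00580 min⁻¹ is, on average over the epsilon run, the way through L. With the direct path from X to G taken away, the epsilon run reaches 12.0% instead of 83.1%.

The earlier runs and the new flask come from a simulation for an exercise; noise was put on by code.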